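A small charge pairs slowly. With the equivalents fixed, a second-order step gives the same percentages, during the first portion, at the same charge multiplied by the time since the start.

| flask | substrate | partner | remark | time |
|---|---|---|---|---|
| dusk | 0.074 M (in portions, 2) | 1.5 equiv | run made earlier; portions every 10 h |  |
| summer | 0.074 M (in portions, 2) | 2.4 equiv | run made earlier; portions every 10 h |  |
| midnight | 0.15 M (in portions, 2) | 1.1 equiv | run made earlier; portions every 10 h |  |
| flask | 0.074 M (in portions, 2) | 1.10 equiv | the portions of substrate follow each other after 10 h, the first at the start | 20 h |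

| run | time / h | mono adduct / % | substrate / % |
|---|---|---|---|
| dusk | 5.00 | 36.0 | 9.1 |
| dusk | 10.0 | 39.0 | 3.3 |
| dusk | 15.0 | 64.5 | 22.0 |
| dusk | 20.0 | 71.4 | 12.7 |
| dusk | 25.0 | 72.7 | 7.9 |
| summer | 2.00 | 32.1 | 15.3 |
| summer | 4.00 | 38.9 | 5.3 |
| summer | 6.00 | 38.8 | 2.5 |
| summer | 12.0 | 58.9 | 23.3 |
| summer | 25.0 | 62.0 | 1.2 |
| midnight | 2.00 | 29.3 | 18.6 |
| midnight | 6.00 | 39.3 | 4.7 |
| midnight | 12.0 | 53.2 | 34.7 |
| midnight | 15.0 | 61.1 | 24.1 |
| midnight | 25.0 | 67.5 | 15.2 |

(scatter of a reading: 0.3 percentage points)

- mono adduct present at 20 h, in percent of the substrate charged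
- substrate present at 20 h, in percent of the substrate charged
- double product present at 20 h, in percent of the substrate charged



For this flask that product over one interval is 44.4 M·min: the charge-time. Midnight has the same equivalents at 0.15 M, so it reaches this charge-time 4.93 h after the start. Its 15.0 h reading, 5.00 h after the second portion, lies about as far past that portion and shows 24.1 % substrate. Past the second portion the rule is not strict: midnight's interval holds twice the charge-time of the flask's, so this reading is a rough guide. That is my first way.

My second way reckons. Between midnight's 2.00 h and 6.00 h readings, the same charge-time leaves about 6.78 % of the flask's charge as substrate. The second portion lifts this to a share s of 56.8 %. Early summer, nearly pseudo-first-order in its excess partner, gives decay rate over c(partner) as k = 3.50 L mol⁻¹ h⁻¹. I take c(substrate) and c(partner) as about equal after the second portion, so s/(1 + s·k·charge-time) gives 23.0 %.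

The ways part. I test the formula on midnight from 12.0 h to 15.0 h: it gives 22.4 % against the reading of 24.1 %. So the formula runs fast, and I commit to the first way, as a rough figure.

The forecast says 66.7 % mono adduct, 24 % substrate and 9.3 % double product, holding that “the decay is almost purely second order”. Its substrate stands close to mine.

The flask gives 65.3 % mono adduct, 23.8 % substrate and 8.54 % double product.

    partner → decomposed reagent (k = 2.70 × 10⁻⁶ s⁻¹)
    substrate ⇌ dormant form (K = 4.10, k = 1.20 × 10⁻⁶ s⁻¹)
    substrate + partner → mono adduct + by-product (k = 0.00100 L mol⁻¹ s⁻¹)
    partner + mono adduct → double product + by-product (k = 8.90 × 10⁻⁵ L mol⁻¹ s⁻¹)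

In this flask, substrate's half-life by its step with partner is 4.0 h at 6.26 h, shorter than 20 h. Mono adduct's half-life by its step with partner is 170 h at 20.0 h, longer than 20 h. The charge-time of 44.4 M·min leaves this flask 6.69 % substrate just before the second portion, at 10.0 h. The neighbour flask charged with 0.030 M has a charge-time of 1080 M·s, equal to that of midnight's 2.00 h reading of 18.6 %. Its second portion then lifts the share to 68.6 %, the formula gives 39.9 %, and the neighbour flask holds 38.6 % substrate.

(The earlier runs and the new flask come from a simulation from invented constants; noise was put on by code.)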